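**Strategy**

Ring A is disconnected as a resorcinol in which the prenyl-bearing carbons C3' and C5' flank C4'–O. C3'–C4' come from a prenyl triisopropylsilyl ynol ether, and C2', C5', C6' and C1' from a prenyl vinylketene released from an acyclic α-diazo vinyl ketone. One operation (Wolff shift, [2+2] addition, 4π opening, 6π closure) forms four ring bonds, sets both prenyl groups by connectivity and leaves the two oxygens differentiated, with C2'–OH free next to unsubstituted C1'. The dihydrocinnamoyl chain of ring B then enters by O-acylation and photo-Fries shift to C1', and fluoride frees both silylated phenols.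

Key step: step 6

Remark: the target has no stereocentre; the stereocentres that appear in 4, 15 and 23 are racemic and transient, and 9 is taken as its purchased THF solution.

**Route**

Step 1
Reactants: 1 5-bromo-2-methylpent-2-ene; 2 acrolein
Product: 4 7-methylocta-1,6-dien-3-ol (racemic), via (4-methylpent-3-en-1-yl)magnesium bromide 3 (not isolated)
Conditions: Mg, THF, 40 °C; then 2, −78 → 0 °C; aq NH4Cl
Reagents that add atoms: magnesium, [Mg] (kept only in 3)
Why: Grignard formation from the primary homoallylic bromide and 1,2-addition to acrolein at low temperature is standard carbonyl addition, and the new carbinol centre forms racemic and needs no control because step 2 oxidises it away.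

Step 2
Reactants: 4 7-methylocta-1,6-dien-3-ol
Product: 5 7-methylocta-1,6-dien-3-one
Conditions: Dess–Martin periodinane, CH2Cl2, 0 °C → rt
Reagents that add atoms: none
Why: Dess–Martin oxidation should convert the secondary allylic alcohol into the vinyl ketone under mild conditions that spare the trisubstituted alkene and limit polymerisation of the enone.

Step 3
Reactants: 5 7-methylocta-1,6-dien-3-one
Product: 7 4-diazo-7-methylocta-1,6-dien-3-one, via trifluoroacetyl ketone 6 (not isolated)
Conditions: LiN(SiMe3)2, THF, −78 °C (5 added slowly); CF3CO2CH2CF3, −78 °C; aq HCl work-up; then MsN3, Et3N, H2O, MeCN, rt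
Reagents that add atoms: methanesulfonyl azide, CS(=O)(=O)N=[N+]=[N-]; 2,2,2-trifluoroethyl trifluoroacetate, O=C(OCC(F)(F)F)C(F)(F)F (its acyl group is kept only in 6)
Why: Deacylative (Regitz-type) diazo transfer by way of the trifluoroacetyl ketone should work because C4 is the only enolisable position of 5, so kinetic deprotonation and Claisen-type trifluoroacetylation give 6, whose activated methine takes the diazo group from MsN3 while the trifluoroacetyl group leaves on the sulfonamide nitrogen.

Step 4
Reactants: 8 prenyl bromide (1-bromo-3-methylbut-2-ene); 9 ethynylmagnesium bromide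
Product: 10 5-methylhex-4-en-1-yne
Conditions: CuBr·SMe2 (5 mol %), 9 (2 equiv), THF, 0 °C → rt; distilled as a THF solution
Reagents that add atoms: none
Why: Copper-catalysed coupling of an alkynyl Grignard reagent with an allylic bromide should give the skipped enyne, the alkynyl group entering at the unhindered primary carbon of the prenyl unit (SN2 rather than SN2' attack at the tertiary terminus) and the excess of 9 suppressing double alkylation.

Step 5
Reactants: 10 5-methylhex-4-en-1-yne
Product: 13 triisopropyl[(5-methylhex-4-en-1-yn-1-yl)oxy]silane, via lithium acetylide 11 (not isolated), via lithium ynolate 12 (not isolated)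
Conditions: n-BuLi, THF, −78 °C; LiOOt-Bu (from t-BuOOH and LiN(SiMe3)2), −78 → 0 °C; i-Pr3SiOTf, −78 → 0 °C
Reagents that add atoms: n-butyllithium, [Li]CCCC (lithium kept only in 11 and 12); tert-butyl hydroperoxide, CC(C)(C)OO; triisopropylsilyl trifluoromethanesulfonate, CC(C)[Si](OS(=O)(=O)C(F)(F)F)(C(C)C)C(C)C
Why: Oxidation of a lithium acetylide by lithium tert-butyl peroxide transfers an electrophilic oxygen to carbon to give the ynolate, and the bulky silyl triflate should trap it on oxygen rather than carbon (ynolate O-silylation) to give a storable triisopropylsilyl ynol ether.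

Step 6
Reactants: 7 4-diazo-7-methylocta-1,6-dien-3-one; 13 triisopropyl[(5-methylhex-4-en-1-yn-1-yl)oxy]silane
Product: 18 2,4-bis(3-methylbut-2-en-1-yl)-3-[(triisopropylsilyl)oxy]phenol, via prenyl vinylketene 14 (not isolated), via 4-vinylcyclobutenone 15 (not isolated), via dienylketene 16 (not isolated), via cyclohexa-2,4-dienone 17 (not isolated)
Conditions: hν (medium-pressure Hg lamp, Pyrex filter), 13 (1.5 equiv), degassed ClCH2CH2Cl, rt; then 80 °C in the dark
Reagents that add atoms: none
Why: Light expels N2 from 7 and the vinyl group shifts from the carbonyl carbon to the former diazo carbon (Wolff shift, C5'–C6') to give vinylketene 14, whose carbonyl carbon is attacked by the nucleophilic prenyl-bearing carbon of ynol ether 13, so that stepwise [2+2] addition closes the four-membered ring of 15 (C2'–C3' and C4'–C5'). On warming, 15 opens by reversible conrotatory 4π cleavage of C2'–C5' to dienylketene 16, which closes ring A by thermal disrotatory 6π electrocyclisation (C1'–C2', six-membered carbocycle) to 17, and enolisation gives phenol 18. The closest known reaction type is the Danheiser benzannulation in its diazo ketone form applied to siloxyalkynes, which delivers resorcinol monosilyl ethers. No stereocentre is carried forward: the quaternary carbon of 15 is racemic and vanishes on ring opening, and only the isomer of 16 that holds the vinyl group cis to the ketene can cyclise, the other returning to 15 by ring closure. The step needs regioselective [2+2] addition, secured by the matched polarity of the silyloxy-substituted alkyne and the ketene (the silyloxy carbon ends up meta to the new hydroxyl and between the two prenyl groups), and Wolff shift rather than 1,2-hydride shift of the carbene, favoured by direct photolysis of the s-Z conformer and by the high migratory aptitude of a vinyl group. The Pyrex filter spares phenol 18 and the isolated prenyl alkenes, the excess of 13 intercepts 14 before 18 can add to it, and the one-carbon tethers keep the prenyl groups from intramolecular ketene cycloaddition.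

Step 7
Reactants: 19 3-(4-hydroxyphenyl)propanoic acid
Product: 21 3-{4-[(tert-butyldimethylsilyl)oxy]phenyl}propanoic acid, via bis-silylated acid 20 (not isolated)
Conditions: t-BuMe2SiCl (2.2 equiv), imidazole, DMF, rt; then AcOH/THF/H2O, rt
Reagents that add atoms: tert-butyldimethylsilyl chloride, CC(C)(C)[Si](C)(C)Cl
Why: Exhaustive silylation followed by selective hydrolysis of the far more labile silyl ester is the standard way to mask only the phenol of a phenolic acid, the aryl silyl ether being stable to dilute acetic acid.

Step 8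
Reactants: 18 2,4-bis(3-methylbut-2-en-1-yl)-3-[(triisopropylsilyl)oxy]phenol; 21 3-{4-[(tert-butyldimethylsilyl)oxy]phenyl}propanoic acid
Product: 22 2,4-bis(3-methylbut-2-en-1-yl)-3-[(triisopropylsilyl)oxy]phenyl 3-{4-[(tert-butyldimethylsilyl)oxy]phenyl}propanoate
Conditions: DCC, DMAP (10 mol %), CH2Cl2, 0 °C → rt
Reagents that add atoms: none
Why: Steglich esterification should acylate the free C2' hydroxyl, DCC activating the acid and DMAP relaying the acyl group, while the C4' oxygen stays silylated.

Step 9
Reactants: 22 the aryl ester of step 8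
Product: 24 3-{4-[(tert-butyldimethylsilyl)oxy]phenyl}-1-{2-hydroxy-3,5-bis(3-methylbut-2-en-1-yl)-4-[(triisopropylsilyl)oxy]phenyl}propan-1-one, via 6-acylcyclohexa-2,4-dienone 23 (not isolated)
Conditions: hν (254 nm, low-pressure Hg lamp, quartz), degassed cyclohexane (high dilution), rt
Reagents that add atoms: none
Why: Photo-Fries rearrangement should work because homolysis of the ester C(O)–O bond gives a caged acyl/aryloxyl radical pair that can recombine productively only at C1', the single unsubstituted ortho position (C3' and the para carbon C5' carry prenyl groups and give dienones that cannot aromatise), and enolisation of 23 gives the hydrogen-bonded, photostable ortho-hydroxy ketone.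

Step 10
Reactants: 24 the bis-silylated dihydrochalcone of step 9
Product: 25 Gancaonin J, 1-[2,4-dihydroxy-3,5-bis(3-methylbut-2-en-1-yl)phenyl]-3-(4-hydroxyphenyl)propan-1-one
Conditions: Bu4NF, AcOH, THF, 0 °C → rt
Reagents that add atoms: none
Why: Fluoride-mediated desilylation should cleave both aryl silyl ethers through pentacoordinate silicon, with acetic acid buffering the phenoxides so that the prenyl groups and the ketone are left untouched.

**Compound list**

1 | 5-bromo-2-methylpent-2-ene | CC(C)=CCCBr | starting material
2 | acrolein (prop-2-enal) | C=CC=O | starting material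
3 | (4-methylpent-3-en-1-yl)magnesium bromide | CC(C)=CCC[Mg]Br | intermediate
4 | 7-methylocta-1,6-dien-3-ol (racemic) | C=CC(O)CCC=C(C)C | intermediate
5 | 7-methylocta-1,6-dien-3-one | C=CC(=O)CCC=C(C)C | intermediate
6 | 1,1,1-trifluoro-3-(3-methylbut-2-en-1-yl)hex-5-ene-2,4-dione (racemic, largely enolised) | C=CC(=O)C(CC=C(C)C)C(=O)C(F)(F)F | intermediate
7 | 4-diazo-7-methylocta-1,6-dien-3-one | C=CC(=O)C(=[N+]=[N-])CC=C(C)C | intermediate
8 | prenyl bromide (1-bromo-3-methylbut-2-ene) | CC(C)=CCBr | starting material
9 | ethynylmagnesium bromide | C#C[Mg]Br | starting material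
10 | 5-methylhex-4-en-1-yne | CC(C)=CCC#C | intermediate
11 | lithium 5-methylhex-4-en-1-yn-1-ide | [Li+].[C-]#CCC=C(C)C | intermediate
12 | lithium 5-methylhex-4-en-1-yn-1-olate | [Li+].[O-]C#CCC=C(C)C | intermediate
13 | triisopropyl[(5-methylhex-4-en-1-yn-1-yl)oxy]silane | CC(C)=CCC#CO[Si](C(C)C)(C(C)C)C(C)C | intermediate
14 | 2-(3-methylbut-2-en-1-yl)buta-1,3-dien-1-one (prenyl vinylketene) | C=CC(CC=C(C)C)=C=O | intermediate
15 | 4-ethenyl-2,4-bis(3-methylbut-2-en-1-yl)-3-[(triisopropylsilyl)oxy]cyclobut-2-en-1-one (racemic) | O=C1C(CC=C(C)C)=C(O[Si](C(C)C)(C(C)C)C(C)C)C1(C=C)CC=C(C)C | intermediate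
16 | (3E)-2,4-bis(3-methylbut-2-en-1-yl)-3-[(triisopropylsilyl)oxy]hexa-1,3,5-trien-1-one (ketene carbon C2 and vinyl carbon C5 cis across C3=C4) | O=C=C(CC=C(C)C)/C(O[Si](C(C)C)(C(C)C)C(C)C)=C(/CC=C(C)C)C=C | intermediate
17 | 2,4-bis(3-methylbut-2-en-1-yl)-3-[(triisopropylsilyl)oxy]cyclohexa-2,4-dien-1-one | O=C1CC=C(CC=C(C)C)C(O[Si](C(C)C)(C(C)C)C(C)C)=C1CC=C(C)C | intermediate
18 | 2,4-bis(3-methylbut-2-en-1-yl)-3-[(triisopropylsilyl)oxy]phenol | CC(C)=CCc1ccc(O)c(CC=C(C)C)c1O[Si](C(C)C)(C(C)C)C(C)C | intermediate
19 | 3-(4-hydroxyphenyl)propanoic acid (phloretic acid) | OC(=O)CCc1ccc(O)cc1 | starting material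
20 | tert-butyldimethylsilyl 3-{4-[(tert-butyldimethylsilyl)oxy]phenyl}propanoate | CC(C)(C)[Si](C)(C)OC(=O)CCc1ccc(O[Si](C)(C)C(C)(C)C)cc1 | intermediate
21 | 3-{4-[(tert-butyldimethylsilyl)oxy]phenyl}propanoic acid | OC(=O)CCc1ccc(O[Si](C)(C)C(C)(C)C)cc1 | intermediate
22 | 2,4-bis(3-methylbut-2-en-1-yl)-3-[(triisopropylsilyl)oxy]phenyl 3-{4-[(tert-butyldimethylsilyl)oxy]phenyl}propanoate | CC(C)=CCc1ccc(OC(=O)CCc2ccc(O[Si](C)(C)C(C)(C)C)cc2)c(CC=C(C)C)c1O[Si](C(C)C)(C(C)C)C(C)C | intermediate
23 | 6-(3-{4-[(tert-butyldimethylsilyl)oxy]phenyl}propanoyl)-2,4-bis(3-methylbut-2-en-1-yl)-3-[(triisopropylsilyl)oxy]cyclohexa-2,4-dien-1-one (racemic) | O=C1C(CC=C(C)C)=C(O[Si](C(C)C)(C(C)C)C(C)C)C(CC=C(C)C)=CC1C(=O)CCc1ccc(O[Si](C)(C)C(C)(C)C)cc1 | intermediate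
24 | 3-{4-[(tert-butyldimethylsilyl)oxy]phenyl}-1-{2-hydroxy-3,5-bis(3-methylbut-2-en-1-yl)-4-[(triisopropylsilyl)oxy]phenyl}propan-1-one | CC(C)=CCc1cc(C(=O)CCc2ccc(O[Si](C)(C)C(C)(C)C)cc2)c(O)c(CC=C(C)C)c1O[Si](C(C)C)(C(C)C)C(C)C | intermediate
25 | Gancaonin J, 1-[2,4-dihydroxy-3,5-bis(3-methylbut-2-en-1-yl)phenyl]-3-(4-hydroxyphenyl)propan-1-one | CC(C)=CCc1cc(C(=O)CCc2ccc(O)cc2)c(O)c(CC=C(C)C)c1O | target

**Step count and risks**

Total step count: 10 steps.
Longest linear sequence: 7 steps (steps 1, 2, 3, 6, 8, 9 and 10).

Steps most likely to fail: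

1. Step 6. The carbene formed from 7 may be lost to 1,2-hydride shift from the neighbouring prenyl CH2, or the acryloyl unit may oligomerise under irradiation, before the Wolff shift delivers ketene to 13.
Fallback (sets out from 8, comes back at 14 and thereby at 18): the same vinylketene is made without light and without a diazo group. Ethyl crotonate is deprotonated at the γ-carbon (LDA, DMPU, THF, −78 °C) and the dienolate is alkylated at its α-carbon by 8 to give ethyl 2-ethenyl-5-methylhex-4-enoate F1. Saponification (LiOH, THF/H2O) gives 2-ethenyl-5-methylhex-4-enoic acid F2, and oxalyl chloride with a trace of DMF gives 2-ethenyl-5-methylhex-4-enoyl chloride F3. Slow addition of F3 to Et3N and 13 in toluene at room temperature should dehydrochlorinate it to 14, which 13 traps as 15. After filtration the solution is heated to 80 °C, and 15 should go on through 16 and 17 to 18. Ketene generation from acid chlorides and ketene addition to siloxyalkynes are both established reactions.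

2. Step 9. Escape of the radical pair from the solvent cage (which returns 18), internal filtering of the light by the strongly absorbing product, or light-driven addition of a phenol to a neighbouring prenyl double bond may hold the conversion low.
Fallback (sets out from 18, comes back at 24): magnesium-mediated ortho-formylation (MgCl2, Et3N, paraformaldehyde, MeCN, reflux) places the carbonyl carbon at C1', the only free ortho position, to give 2-hydroxy-3,5-bis(3-methylbut-2-en-1-yl)-4-[(triisopropylsilyl)oxy]benzaldehyde F4. Commercial 4-(2-bromoethyl)phenol is silylated (t-BuMe2SiCl, imidazole, DMF) to [4-(2-bromoethyl)phenoxy](tert-butyl)dimethylsilane F5 and converted with Mg in THF into {2-[4-(tert-butyldimethylsilyloxy)phenyl]ethyl}magnesium bromide F6. F4 is first deprotonated with i-PrMgCl and then takes up F6 at 0 °C to give the racemic carbinol 3-{4-[(tert-butyldimethylsilyl)oxy]phenyl}-1-{2-hydroxy-3,5-bis(3-methylbut-2-en-1-yl)-4-[(triisopropylsilyl)oxy]phenyl}propan-1-ol F7. MnO2 in CH2Cl2 should then oxidise this benzylic alcohol to 24.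

3. Step 3. Conjugate addition of the amide base or of the enolate to the vinyl ketone (oligomerisation) may compete with clean enolisation, so that little 6 is formed.
Fallback (sets out from 5, comes back at 6): soft enolisation with Me3SiOTf and Et3N in CH2Cl2 at 0 °C gives the silyl dienol ether trimethyl{[(3Z)-7-methylocta-1,3,6-trien-3-yl]oxy}silane F8 without any lithium enolate. C-Acylation of F8 with trifluoroacetic anhydride (CH2Cl2, 0 °C) gives 6, which takes up the diazo group as in the second half of step 3.

Further compounds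
F1 | step 6 | ethyl 2-ethenyl-5-methylhex-4-enoate (racemic) | CCOC(=O)C(C=C)CC=C(C)C
F2 | step 6 | 2-ethenyl-5-methylhex-4-enoic acid (racemic) | OC(=O)C(C=C)CC=C(C)C
F3 | step 6 | 2-ethenyl-5-methylhex-4-enoyl chloride (racemic) | ClC(=O)C(C=C)CC=C(C)C
F4 | step 9 | 2-hydroxy-3,5-bis(3-methylbut-2-en-1-yl)-4-[(triisopropylsilyl)oxy]benzaldehyde | CC(C)=CCc1cc(C=O)c(O)c(CC=C(C)C)c1O[Si](C(C)C)(C(C)C)C(C)C
F5 | step 9 | [4-(2-bromoethyl)phenoxy](tert-butyl)dimethylsilane | BrCCc1ccc(O[Si](C)(C)C(C)(C)C)cc1
F6 | step 9 | {2-[4-(tert-butyldimethylsilyloxy)phenyl]ethyl}magnesium bromide | Br[Mg]CCc1ccc(O[Si](C)(C)C(C)(C)C)cc1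
F7 | step 9 | 3-{4-[(tert-butyldimethylsilyl)oxy]phenyl}-1-{2-hydroxy-3,5-bis(3-methylbut-2-en-1-yl)-4-[(triisopropylsilyl)oxy]phenyl}propan-1-ol (racemic) | CC(C)=CCc1cc(C(O)CCc2ccc(O[Si](C)(C)C(C)(C)C)cc2)c(O)c(CC=C(C)C)c1O[Si](C(C)C)(C(C)C)C(C)C
F8 | step 3 | trimethyl{[(3Z)-7-methylocta-1,3,6-trien-3-yl]oxy}silane | C=C/C(O[Si](C)(C)C)=C/CC=C(C)C
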